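## Structural features

The target is a linear procyanidin trimer of three (2R,3R)-epicatechin units in which every O3 carries a galloyl (3,4,5-trihydroxybenzoyl) ester. C4 of the top unit T is bonded to C6 of ring A of the middle unit M (4β→6), and C4 of M is bonded to C8 of ring A of the lower unit L (4β→8). Each unit is a chroman (benzene ring A fused to pyran ring C) with a 3,4-dihydroxyphenyl ring B on C2. The eight stereocentres form three contiguous sets: C2–C3–C4 in T (2R,3R,4S) and in M (2R,3R,4R), each 2,3-cis and 3,4-trans, and C2–C3 in L (2R,3R, cis). The free trimer carries twelve phenolic hydroxyls on rings A and B and three aliphatic O3–H groups (fifteen hydroxyls in all), and the target has twenty-one free phenols once the nine galloyl hydroxyls are added. Fragile elements are the interflavan C4–aryl bonds (reversible acid-induced ionisation at C4), the catechol, phloroglucinol and pyrogallol rings (oxidation above neutral pH, base-induced opening of ring C with loss of the C2 configuration) and the three aryl esters. The real difficulties are the 4→6 regiochemistry of the T–M bond (C8 of a flavan is normally the more nucleophilic position), the 4β configuration at both junctions, and acylation of three hindered secondary alcohols beside twelve more acidic and more accessible phenols. The key step exploits the one motif that occurs three times, the O3–H on ring C of a (2R,3R) 2,3-cis-flavan-3-ol, which is the recognition element of glucogallin-dependent galloyltransferases.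

## Logic of the disconnections

The three ester bonds O3–C(=O) on units T, M and L of 17 are cut first, giving 11 and three molecules of the activated acyl donor 14. All nine galloyl phenols leave with the donor, and 11 carries no protecting group, so no protecting-group pattern has to tell O3 from phenol. The demand on the forward step is complete O3 selectivity on all three units and full triple turnover, which only an active site can be expected to deliver.

The anomeric ester bond C1–O of 14 is cut to give 12 and 13. An inverting glucosyltransferase sets the β configuration directly on the unprotected acid, so neither partner needs benzyl protection. The forward step must avoid acyl migration and hydrolysis of the 1-O-acyl ester, so it is run near neutral pH and worked up slightly acidic.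

In 11 the twelve phenolic O–H bonds and the aryl C–H bonds at C6 and C8 of T and at C8 of M are traced back to twelve benzyl ethers and three aryl bromides in 10. One hydrogenolysis must cleave all fifteen bonds without acid reaching the interflavan bonds. The three O3–H of 10 are traced back to the acetates of 9, which block O-alkylation and give anchimeric assistance at C4 during the couplings. With free O3–H and protected phenols, 10 is also the branch point for a purely chemical galloylation.

The bond C4(M)–C8(L) of 9 is cut to give 8 and 3. This lets unit L enter as a simple nucleophile reacting through its innately most reactive position, C8. The forward step must ionise C4 of M without acid strong enough to reopen the T–M bond, hence a thioether leaving group and a neutral thiophilic promoter. Attack anti to the C3 acetate must set C4 of M as 4β.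

The bond C4(T)–C6(M) of 8 is cut to give 5 and 7. This is the bond with the unusual regiochemistry, and three design elements secure it. A bromide on C8 of 7 leaves C6 as the only nucleophilic ring position. Bromides on both C6 and C8 of 5 prevent the electrophile from condensing with itself while it waits for the deactivated C6 of 7. The thioether on C4 of 7 is inert to the hard Lewis acid that ionises the ether on C4 of 5. The demand is that C6 of 7 is still nucleophilic enough, and that attack occurs anti to the C3 acetate of 5 (4β).

Both 5 and 7 (through 6) are traced back to the common ether 4, by double or single ring bromination and by exchange of alkoxy for arylthio at C4. Benzylic oxidation at C4 connects 4 to 3, and acetylation and phenol benzylation connect 3 through 2 to 1. All C2 and C3 stereocentres of the target are bought with 1, so the route has to set only C4 of T and C4 of M.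

## Other disconnections considered

Alternative 1: The cut runs through ring A of unit L, removing C8–C8a, C6–C7 and C4a–C8a. This leaves a siloxyalkyne on C4 of M (A2) and a 3-benzyloxy-4-cinnamylcyclobutenone whose cinnamyl aryl group is 3,4-bis(benzyloxy)phenyl (A3). In the forward direction, heating would open the four-membered ring of A3 electrocyclically, and the ketene so formed would add to the alkyne of A2 in a [2+2] manner. A second electrocyclic opening, 6π closure and tautomerisation would then give the phenol A1 (Danheiser benzannulation).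
- In its favour: the M–L regiochemistry is fixed by construction, because the carbon that becomes C8 is the alkyne carbon already bonded to C4 of M. The three oxygens of the new ring come out differentiated (free C8a–OH, silyl ether on C7, benzyl ether on C5). The neutral thermal conditions spare the acid-labile T–M bond.
- Against it here: A2 needs an ynol silyl ether carbon on C4 of M with 4β configuration, for which flavan chemistry offers no direct entry. After A1 the whole of ring C of L is still missing: the cinnamyl alkene must be dihydroxylated enantioselectively, closed onto the C8a phenol and brought into the 2,3-cis series. The silyl groups must then be exchanged, three gallates attached to a fully protected trimer, and the benzyl ethers and the bromide removed.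
- Comparison: on M–L regiochemistry this plan is the better of the two, since the chosen route relies on the innate C8 preference of 3. On the T–M bond it is only the equal, because the bromide on C8 of M in A1 points to the same capped cationic coupling. On mechanistic predictability it is also the better, a pericyclic cascade being easier to foresee than acceptance of a trimer by an enzyme. It is worse on stereochemistry (two stereocentres of L made instead of bought) and on step economy, where roughly twice the operations of the chosen route must be expected. It does not address the O3-versus-phenol problem at all.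

Alternative 2: The cut removes C3–C4 and O1–C2 of ring C of M. Ring A of M becomes a phloroglucinol linchpin that carries T para to its free phenol and, ortho to that phenol, the carbinol carbon bonded to C8 of L (the o-hydroxybenzhydrol A5). The two-carbon partner is the (Z)-enol gallate A6. Forward, loss of water from A5 (heat or mild acid) would unmask an o-quinone methide (O1=C8a–C4a=C4). This would add A6 in an inverse-electron-demand hetero-Diels–Alder reaction, C4 bonding to the acyloxy-bearing carbon and O1 to the benzylic carbon, to give A4.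
- In its favour: the gallate of M, the most hindered of the three, is in place before the ring exists. The Z geometry of A6 is carried suprafacially into the 2,3-cis relationship, and the plan is highly convergent. A4 is one hydrogenolysis away from 17, so on the endgame it is the equal of the chosen plan or better, needing neither an enzyme nor any selective acylation.
- Against it here: C2, C3 and C4 of M are created at once, and the cycloaddition controls only their mutual relationship (cis from the alkene geometry, 3,4-trans only if the exo/endo preference and the methide geometry cooperate). The absolute sense must be induced by the stereocentres of T and L, which sit beyond two aryl rings, so a mixture of diastereomeric trimers that are hard to separate is the likely outcome. The acyloxy group lowers the nucleophilicity of the styrene, so methide dimerisation or addition with the opposite regiochemistry may compete. A5 and A6 also carry nucleophile-sensitive aryl esters through the step.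
- Comparison: structurally this plan builds ring C of M, whereas the chosen plan keeps all three pyran rings of 1 intact and never has to set C2 or C3. Mechanistically both key steps lack direct precedent on this substrate class; the cycloaddition is the more predictable in rate, the enzymatic transfer the more predictable in stereochemical outcome, since it creates no stereocentre. In step count to the key-step substrates the two are comparable at best, because A5 requires T and L to be made separately as protected gallates and then joined through the linchpin.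

Alternative 3: The cut is the O1–C2 bond of ring C of L. The precursor is the α-diazo ketone A8, in which ring A of L carries a free C8a phenol and a CH2–CO–C(N2)–aryl chain on C4a. Forward, Rh2(OAc)4 would decompose the diazo group to a rhodium carbene at the future C2. The phenol oxygen would add to it and a proton shift would complete the O–H insertion, closing the six-membered ring as the 2-aryl-chroman-3-one A7.
- In its favour: intramolecular phenol O–H insertion by aryl-substituted carbenes is fast and well understood, loss of N2 makes it irreversible, and the conditions are neutral. The T and M gallates and both interflavan bonds are already in place. The C3 ketone offers a handle for setting 2,3-cis by hydride delivery anti to the C2 aryl group.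
- Against it here: C2 is formed without control by the rest of the molecule and stays epimerisable (α to the ketone, benzylic and α to oxygen). The enolisable chroman-3-one is prone to air oxidation, and the cis-selective reduction must spare two aryl esters. After A7 three more operations are needed (reduction, galloylation of O3 of L, hydrogenolysis). The carbene also has other outlets in a substrate full of benzylic ether CH2 groups and electron-rich arenes (C–H insertion, arene cyclopropanation). A8 itself needs a regioselective diazo transfer to a ketone with two benzylic α-positions.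
- Comparison: at the T–M junction this plan is the equal of the chosen one, since the bromide on C8 of M in A7 points to the same capped cationic coupling. On precedent for the bond-forming event it is the better, because phenol O–H insertion is established and triple enzymatic galloylation of an oligomer is not. On structure and step economy it is the worse: it rebuilds without control a stereocentre that the chosen route takes unchanged from 1, it still needs full benzyl protection to place the gallates, and the way to A8 is considerably longer than the ten-step line to 17.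

Key step: step 12

Assumption: in step 12 the least hindered O3 (unit L) is taken to react first, then that of T and last that of M; any other order passes through isomeric mono- and di-gallates and ends at the same product. The two enzymes are taken to be produced by heterologous expression.

## Route

Step 1
Reactants: 1 (−)-epicatechin
Product: 2 tetra-O-benzylepicatechin (5,7,3',4'-tetra-O-benzyl-(−)-epicatechin, 2R,3R, free O3–H)
Conditions: BnBr (4.4 equiv), K2CO3 (4.4 equiv), DMF, 0 °C → rt, Ar
Reagents that add atoms: benzyl bromide, BrCc1ccccc1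
Why: Williamson ether synthesis; K2CO3 ionises only the four phenols, so the secondary O3–H stays free. Kept cold and oxygen-free, ring C does not open under base and C2 and C3 are untouched.

Step 2
Reactants: 2 tetra-O-benzylepicatechin
Product: 3 tetra-O-benzylepicatechin acetate (3-O-acetyl-5,7,3',4'-tetra-O-benzyl-(−)-epicatechin)
Conditions: Ac2O, pyridine, DMAP (cat.), CH2Cl2, rt
Reagents that add atoms: acetic anhydride, CC(=O)OC(C)=O
Why: DMAP-catalysed acylation of the secondary alcohol. The acetate later blocks O-alkylation and gives neighbouring-group participation at C4.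

Step 3
Reactants: 3 tetra-O-benzylepicatechin acetate
Product: 4 benzylic ether (3-O-acetyl-5,7,3',4'-tetra-O-benzyl-4β-(2-ethoxyethoxy)epicatechin, 2,3-cis-3,4-trans)
Conditions: DDQ (2 equiv), 2-ethoxyethanol (5 equiv), CH2Cl2, rt
Reagents that add atoms: 2-ethoxyethanol, CCOCCO
Why: Oxidative benzylic functionalisation; DDQ abstracts hydride from C4, which is activated by O1 and the 5- and 7-benzyloxy groups. The alcohol traps the cation anti to the C3 acetate and the C2 aryl group, giving the 4β ether; this centre only carries a leaving group.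

Step 4
Reactants: 4 benzylic ether
Product: 5 dibromo benzylic ether (3-O-acetyl-5,7,3',4'-tetra-O-benzyl-6,8-dibromo-4β-(2-ethoxyethoxy)epicatechin; doubly capped electrophile for unit T)
Conditions: NBS (2.2 equiv), CH2Cl2, −40 °C → rt
Reagents that add atoms: N-bromosuccinimide, O=C1CCC(=O)N1Br
Why: Electrophilic aromatic bromination; ring A is a phloroglucinol triether and takes bromine at C8 and then at C6. With both positions capped the future electrophile cannot condense with itself.

Step 5
Reactants: 4 benzylic ether
Product: 6 bromo benzylic ether (3-O-acetyl-5,7,3',4'-tetra-O-benzyl-8-bromo-4β-(2-ethoxyethoxy)epicatechin)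
Conditions: NBS (1.0 equiv), CH2Cl2, −78 → 0 °C
Reagents that add atoms: N-bromosuccinimide, O=C1CCC(=O)N1Br
Why: Electrophilic aromatic bromination with one equivalent at low temperature should go to C8, which is less hindered than C6 (flanked by two benzyloxy groups). The bromide blocks C8 so that the later coupling can only occur at C6.

Step 6
Reactants: 6 bromo benzylic ether
Product: 7 bromo thioether (3-O-acetyl-5,7,3',4'-tetra-O-benzyl-8-bromo-4β-(2,6-dimethylphenylthio)epicatechin; nucleophile for unit M)
Conditions: 2,6-dimethylbenzenethiol (3 equiv), BF3·OEt2 (0.5 equiv), CH2Cl2, −78 → −40 °C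
Reagents that add atoms: 2,6-dimethylbenzenethiol, Cc1cccc(C)c1S
Why: Lewis acid-mediated SN1 thiolysis; ionisation at C4 and capture by the thiol anti to the acetate gives the 4β thioether. This leaving group is not activated by BF3·OEt2 at low temperature, so it is orthogonal to the alkoxy group of 5.

Step 7
Reactants: 5 dibromo benzylic ether; 7 bromo thioether (1.5 equiv)
Product: 8 dimer thioether ([3-O-acetyl-5,7,3',4'-tetra-O-benzyl-6,8-dibromoepicatechin]-(4β→6)-[3-O-acetyl-5,7,3',4'-tetra-O-benzyl-8-bromo-4β-(2,6-dimethylphenylthio)epicatechin])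
Conditions: BF3·OEt2 (0.5 equiv), 4 Å MS, CH2Cl2, −78 → −20 °C
Reagents that add atoms: none
Why: Friedel–Crafts alkylation with halogen capping; BF3·OEt2 ionises only the C4 ether of 5, and the cation is attacked by C6 of 7, the only free nucleophilic ring position in the flask. Attack anti to the participating C3 acetate and the C2 aryl group sets C4 of T as 4β (3,4-trans, 4S).

Step 8
Reactants: 8 dimer thioether; 3 tetra-O-benzylepicatechin acetate (3 equiv)
Product: 9 protected trimer triacetate ([3-O-acetyl-tetra-O-benzyl-6,8-dibromoepicatechin]-(4β→6)-[3-O-acetyl-tetra-O-benzyl-8-bromoepicatechin]-(4β→8)-[3-O-acetyl-tetra-O-benzylepicatechin])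
Conditions: NIS (1.2 equiv), 4 Å MS, CH2Cl2, −78 → −30 °C
Reagents that add atoms: none
Why: Thiophilic activation followed by Friedel–Crafts alkylation; NIS turns the thioether into an iodosulfonium leaving group under neutral conditions, and the C4 cation of M is captured by C8 of 3, the most nucleophilic position of an unblocked flavan. Attack anti to the C3 acetate sets C4 of M as 4β (4S), and the excess of 3 suppresses a second alkylation.

Step 9
Reactants: 9 protected trimer triacetate
Product: 10 benzylated trimer triol (dodeca-O-benzyl trimer with 6,8-dibromo on unit T, 8-bromo on unit M and three free O3–H)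
Conditions: NaOMe (cat.), MeOH–THF, 40 °C
Reagents that add atoms: none
Why: Zemplén transesterification removes the three acetates. Benzyl ethers, aryl bromides and interflavan bonds are inert to methoxide, and with all phenols protected ring C cannot open.

Step 10
Reactants: 10 benzylated trimer triol
Product: 11 free trimer (epicatechin-(4β→6)-epicatechin-(4β→8)-epicatechin)
Conditions: H2 (1 atm), Pd(OH)2/C, NaOAc (3.3 equiv), THF–MeOH–H2O, rt; desalting on Sephadex LH-20, lyophilisation
Reagents that add atoms: none
Why: Heterogeneous hydrogenolysis cleaves the twelve benzyl ethers and hydrodebrominates the three aryl bromides in one operation. NaOAc takes up the HBr so that the acid-labile interflavan bonds are not ionised; no stereocentre is involved.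

Step 11
Reactants: 12 gallic acid; 13 uridine 5'-diphospho-α-D-glucose
Product: 14 β-glucogallin (1-O-galloyl-β-D-glucopyranose)
Conditions: recombinant UGT84A-type gallate 1-O-β-glucosyltransferase, HEPES buffer pH 7.0, 30 °C; acidification to pH 4, C18 chromatography
Reagents that add atoms: none
Why: Known enzymatic glucosyl transfer by an inverting family 1 glycosyltransferase; the carboxylate of gallic acid displaces UDP at C1 of the α-configured donor, which sets the β anomeric configuration.

Step 12
Reactants: 11 free trimer; 14 β-glucogallin (10 equiv, in portions)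
Product: 17 epicatechin-3-O-gallate-(4β→6)-epicatechin-3-O-gallate-(4β→8)-epicatechin-3-O-gallate (target), via trimer monogallate 15 (not isolated), via trimer digallate 16 (not isolated)
Conditions: recombinant tea serine carboxypeptidase-like galloyltransferase (epicatechin:1-O-galloyl-β-D-glucose O-galloyltransferase), ascorbic acid, MES buffer pH 6.0, N2, 30 °C; Sephadex LH-20, then preparative reversed-phase HPLC
Reagents that add atoms: none
Why: Proposed new method: the energy-rich 1-O-acyl-β-glucose ester 14 should galloylate the active-site serine of the acyltransferase (Ser–His–Asp triad) with release of glucose, and the acyl-enzyme should then be attacked by the aliphatic O3–H of a bound (2R,3R) 2,3-cis-flavan-3-ol unit; three such cycles lead through 15 and 16 to 17. The closest known reaction type is the 3-O-galloylation of monomeric epicatechin and epigallocatechin by the glucogallin-dependent galloyltransferase of tea leaf; transfer to the units of a procyanidin oligomer has not been shown. No ring is closed and no stereocentre is created: the three new bonds are the O3–C(=O) ester bonds, and C3 keeps its configuration because the C3–O bond is never broken. The selectivity needed is O3 against twelve ring A and ring B phenols (and against the hydroxyls of the donor), and it rests on the positioning of ring C in the active site, not on intrinsic nucleophilicity, since phenols would win with any small acyl donor. Complete triple turnover is to be driven by a large excess of 14 and repeated enzyme charges. The mildly acidic, oxygen-free buffer with ascorbic acid protects the catechol and pyrogallol rings and the interflavan bonds and avoids base-induced hydrolysis of the product esters. The hindered O3 of units T and M, each flanked by a C4 aryl group, is where the enzyme is most likely to fail.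

## Compound list

1 | (−)-epicatechin, (2R,3R) | O[C@@H]1Cc2c(O)cc(O)cc2O[C@@H]1c1ccc(O)c(O)c1 | starting material
2 | 5,7,3',4'-tetra-O-benzyl-(−)-epicatechin | O[C@@H]1Cc2c(OCc5ccccc5)cc(OCc5ccccc5)cc2O[C@@H]1c1ccc(OCc5ccccc5)c(OCc5ccccc5)c1 | intermediate
3 | 3-O-acetyl-5,7,3',4'-tetra-O-benzyl-(−)-epicatechin | CC(=O)O[C@@H]1Cc2c(OCc5ccccc5)cc(OCc5ccccc5)cc2O[C@@H]1c1ccc(OCc5ccccc5)c(OCc5ccccc5)c1 | intermediate
4 | 3-O-acetyl-5,7,3',4'-tetra-O-benzyl-4β-(2-ethoxyethoxy)epicatechin (3,4-trans) | CC(=O)O[C@@H]1[C@@H](OCCOCC)c2c(OCc5ccccc5)cc(OCc5ccccc5)cc2O[C@@H]1c1ccc(OCc5ccccc5)c(OCc5ccccc5)c1 | intermediate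
5 | 3-O-acetyl-5,7,3',4'-tetra-O-benzyl-6,8-dibromo-4β-(2-ethoxyethoxy)epicatechin | CC(=O)O[C@@H]1[C@@H](OCCOCC)c2c(OCc5ccccc5)c(Br)c(OCc5ccccc5)c(Br)c2O[C@@H]1c1ccc(OCc5ccccc5)c(OCc5ccccc5)c1 | intermediate
6 | 3-O-acetyl-5,7,3',4'-tetra-O-benzyl-8-bromo-4β-(2-ethoxyethoxy)epicatechin | CC(=O)O[C@@H]1[C@@H](OCCOCC)c2c(OCc5ccccc5)cc(OCc5ccccc5)c(Br)c2O[C@@H]1c1ccc(OCc5ccccc5)c(OCc5ccccc5)c1 | intermediate
7 | 3-O-acetyl-5,7,3',4'-tetra-O-benzyl-8-bromo-4β-(2,6-dimethylphenylthio)epicatechin | CC(=O)O[C@@H]1[C@@H](Sc6c(C)cccc6C)c2c(OCc5ccccc5)cc(OCc5ccccc5)c(Br)c2O[C@@H]1c1ccc(OCc5ccccc5)c(OCc5ccccc5)c1 | intermediate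
8 | dimer thioether: (4β→6)-linked dimer, unit T with 6,8-dibromo and 3-OAc, unit M with 8-bromo, 3-OAc and 4β-(2,6-dimethylphenylthio), eight benzyl ethers | CC(=O)O[C@@H]1[C@@H](c2c(OCc5ccccc5)c(Br)c3c(c2OCc5ccccc5)[C@H](Sc6c(C)cccc6C)[C@@H](OC(C)=O)[C@@H](c2ccc(OCc5ccccc5)c(OCc5ccccc5)c2)O3)c2c(OCc5ccccc5)c(Br)c(OCc5ccccc5)c(Br)c2O[C@@H]1c1ccc(OCc5ccccc5)c(OCc5ccccc5)c1 | intermediate
9 | protected trimer triacetate: T(6,8-dibromo)-(4β→6)-M(8-bromo)-(4β→8)-L, twelve benzyl ethers, three 3-O-acetates | CC(=O)O[C@@H]1[C@@H](c2c(OCc5ccccc5)c(Br)c3c(c2OCc5ccccc5)[C@H](c2c(OCc5ccccc5)cc(OCc5ccccc5)c4c2O[C@H](c2ccc(OCc5ccccc5)c(OCc5ccccc5)c2)[C@H](OC(C)=O)C4)[C@@H](OC(C)=O)[C@@H](c2ccc(OCc5ccccc5)c(OCc5ccccc5)c2)O3)c2c(OCc5ccccc5)c(Br)c(OCc5ccccc5)c(Br)c2O[C@@H]1c1ccc(OCc5ccccc5)c(OCc5ccccc5)c1 | intermediate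
10 | benzylated trimer triol: as 9 with three free O3–H | O[C@@H]1[C@@H](c2c(OCc5ccccc5)c(Br)c3c(c2OCc5ccccc5)[C@H](c2c(OCc5ccccc5)cc(OCc5ccccc5)c4c2O[C@H](c2ccc(OCc5ccccc5)c(OCc5ccccc5)c2)[C@H](O)C4)[C@@H](O)[C@@H](c2ccc(OCc5ccccc5)c(OCc5ccccc5)c2)O3)c2c(OCc5ccccc5)c(Br)c(OCc5ccccc5)c(Br)c2O[C@@H]1c1ccc(OCc5ccccc5)c(OCc5ccccc5)c1 | intermediate
11 | epicatechin-(4β→6)-epicatechin-(4β→8)-epicatechin | O[C@@H]1[C@@H](c2c(O)cc3c(c2O)[C@H](c2c(O)cc(O)c4c2O[C@H](c2ccc(O)c(O)c2)[C@H](O)C4)[C@@H](O)[C@@H](c2ccc(O)c(O)c2)O3)c2c(O)cc(O)cc2O[C@@H]1c1ccc(O)c(O)c1 | intermediate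
12 | gallic acid | OC(=O)c1cc(O)c(O)c(O)c1 | starting material
13 | uridine 5'-diphospho-α-D-glucose | OC[C@H]1O[C@H](OP(=O)(O)OP(=O)(O)OC[C@H]2O[C@@H](n3ccc(=O)[nH]c3=O)[C@H](O)[C@@H]2O)[C@H](O)[C@@H](O)[C@@H]1O | starting material
14 | β-glucogallin (1-O-galloyl-β-D-glucopyranose) | OC[C@H]1O[C@@H](OC(=O)c2cc(O)c(O)c(O)c2)[C@H](O)[C@@H](O)[C@@H]1O | intermediate
15 | trimer monogallate, galloyl on O3 of unit L | O[C@@H]1[C@@H](c2c(O)cc3c(c2O)[C@H](c2c(O)cc(O)c4c2O[C@H](c2ccc(O)c(O)c2)[C@H](OC(=O)c2cc(O)c(O)c(O)c2)C4)[C@@H](O)[C@@H](c2ccc(O)c(O)c2)O3)c2c(O)cc(O)cc2O[C@@H]1c1ccc(O)c(O)c1 | intermediate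
16 | trimer digallate, galloyl on O3 of units L and T | O=C(O[C@@H]1[C@@H](c2c(O)cc3c(c2O)[C@H](c2c(O)cc(O)c4c2O[C@H](c2ccc(O)c(O)c2)[C@H](OC(=O)c2cc(O)c(O)c(O)c2)C4)[C@@H](O)[C@@H](c2ccc(O)c(O)c2)O3)c2c(O)cc(O)cc2O[C@@H]1c1ccc(O)c(O)c1)c1cc(O)c(O)c(O)c1 | intermediate
17 | epicatechin-3-O-gallate-(4β→6)-epicatechin-3-O-gallate-(4β→8)-epicatechin-3-O-gallate | O=C(O[C@@H]1[C@@H](c2c(O)cc3c(c2O)[C@H](c2c(O)cc(O)c4c2O[C@H](c2ccc(O)c(O)c2)[C@H](OC(=O)c2cc(O)c(O)c(O)c2)C4)[C@@H](OC(=O)c2cc(O)c(O)c(O)c2)[C@@H](c2ccc(O)c(O)c2)O3)c2c(O)cc(O)cc2O[C@@H]1c1ccc(O)c(O)c1)c1cc(O)c(O)c(O)c1 | target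

## Step count and risk

Total step count: 12. Longest linear sequence: 10 steps (steps 1, 2, 3, 5, 6, 7, 8, 9, 10, 12); steps 4 and 11 are side branches.

Least certain steps:

**Step 12 (key step, Proposed new method).** The transfer may stall after the first or second galloylation because the active site, shaped for a monomeric flavan-3-ol, does not admit the C4-arylated rings C of T and M. Hydrolysis of the donor and oxidation of the substrate would then dominate over the long reaction time. Fallback by known chemistry, setting out from 10: Steglich esterification of the three O3–H with 3,4,5-tris(benzyloxy)benzoic acid (DCC, DMAP, CH2Cl2, rt to 40 °C) should give the perbenzylated tri-gallate tribromide F1. Hydrogenolysis (H2, Pd(OH)2/C, NaOAc, THF–MeOH–H2O) then removes twenty-one benzyl groups and three bromides and comes back to the route at 17; steps 10 to 12 are bypassed.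

**Step 7.** Capture of the C4 cation by the bromine-deactivated, doubly flanked C6 of 7 may be slow. In that time the Lewis acid may begin to ionise the C4 thioether, so that the orthogonality of the two leaving groups is lost and oligomerisation of the nucleophile sets in. Fallback, setting out from 5 and 6: thiolysis of 5 (2,6-dimethylbenzenethiol, BF3·OEt2, −78 °C) gives the dibromo thioether F2. Activating F2 with NIS in the presence of 6, whose C4 ether is inert without Lewis acid, gives the dimer C4 ether F3. Coupling F3 with 3 under BF3·OEt2 returns to the route at 9; steps 6 to 8 are bypassed.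

**Step 8.** Iodination of the electron-rich ring A of 3 by NIS may compete with activation of the hindered thioether, and partial attack through C6 of 3 may erode the regioselectivity. Fallback, setting out from 8: treatment with NIS in CH2Cl2–MeOH with no arene nucleophile present exchanges the thioether for methoxy and gives the dimer C4 methyl ether F4. Friedel–Crafts coupling of F4 with 3 under catalytic TMSOTf at −78 °C then returns to the route at 9.

**Step 10.** Hydrodebromination at the hindered C6 of T may lag behind debenzylation, or sulfur residues from step 8 may poison the catalyst. The prolonged exposure then needed favours acid-induced interflavan cleavage and oxidation of the free polyphenol. Fallback, setting out from 10: radical hydrodebromination (Bu3SnH, AIBN, toluene, 90 °C) gives the bromine-free benzylated trimer triol F5. Base-free hydrogenolysis of F5 (H2, Pd(OH)2/C, THF–MeOH) returns to the route at 11.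

## Further compounds

F1 | step 12 | perbenzylated tri-gallate tribromide (10 with three 3,4,5-tris(benzyloxy)benzoyl esters on O3) | O=C(O[C@@H]1[C@@H](c2c(OCc5ccccc5)c(Br)c3c(c2OCc5ccccc5)[C@H](c2c(OCc5ccccc5)cc(OCc5ccccc5)c4c2O[C@H](c2ccc(OCc5ccccc5)c(OCc5ccccc5)c2)[C@H](OC(=O)c2cc(OCc5ccccc5)c(OCc5ccccc5)c(OCc5ccccc5)c2)C4)[C@@H](OC(=O)c2cc(OCc5ccccc5)c(OCc5ccccc5)c(OCc5ccccc5)c2)[C@@H](c2ccc(OCc5ccccc5)c(OCc5ccccc5)c2)O3)c2c(OCc5ccccc5)c(Br)c(OCc5ccccc5)c(Br)c2O[C@@H]1c1ccc(OCc5ccccc5)c(OCc5ccccc5)c1)c1cc(OCc5ccccc5)c(OCc5ccccc5)c(OCc5ccccc5)c1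
F2 | step 7 | 3-O-acetyl-5,7,3',4'-tetra-O-benzyl-6,8-dibromo-4β-(2,6-dimethylphenylthio)epicatechin | CC(=O)O[C@@H]1[C@@H](Sc6c(C)cccc6C)c2c(OCc5ccccc5)c(Br)c(OCc5ccccc5)c(Br)c2O[C@@H]1c1ccc(OCc5ccccc5)c(OCc5ccccc5)c1
F3 | step 7 | dimer C4 ether (as 8 with 4β-(2-ethoxyethoxy) on C4 of unit M) | CC(=O)O[C@@H]1[C@@H](c2c(OCc5ccccc5)c(Br)c3c(c2OCc5ccccc5)[C@H](OCCOCC)[C@@H](OC(C)=O)[C@@H](c2ccc(OCc5ccccc5)c(OCc5ccccc5)c2)O3)c2c(OCc5ccccc5)c(Br)c(OCc5ccccc5)c(Br)c2O[C@@H]1c1ccc(OCc5ccccc5)c(OCc5ccccc5)c1
F4 | step 8 | dimer C4 methyl ether (as 8 with 4β-methoxy on C4 of unit M) | CC(=O)O[C@@H]1[C@@H](c2c(OCc5ccccc5)c(Br)c3c(c2OCc5ccccc5)[C@H](OC)[C@@H](OC(C)=O)[C@@H](c2ccc(OCc5ccccc5)c(OCc5ccccc5)c2)O3)c2c(OCc5ccccc5)c(Br)c(OCc5ccccc5)c(Br)c2O[C@@H]1c1ccc(OCc5ccccc5)c(OCc5ccccc5)c1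
F5 | step 10 | bromine-free benzylated trimer triol (dodeca-O-benzyl derivative of 11) | O[C@@H]1[C@@H](c2c(OCc5ccccc5)cc3c(c2OCc5ccccc5)[C@H](c2c(OCc5ccccc5)cc(OCc5ccccc5)c4c2O[C@H](c2ccc(OCc5ccccc5)c(OCc5ccccc5)c2)[C@H](O)C4)[C@@H](O)[C@@H](c2ccc(OCc5ccccc5)c(OCc5ccccc5)c2)O3)c2c(OCc5ccccc5)cc(OCc5ccccc5)cc2O[C@@H]1c1ccc(OCc5ccccc5)c(OCc5ccccc5)c1
A1 | alternative 1 | benzannulation product: T–M dimer (O3 tert-butyldimethylsilyl ethers, bromide on C8 of M) carrying on C4 of M the new ring A of L (free C8a–OH, C7 triisopropylsilyl ether, C5 benzyl ether, C4a (E)-3-[3,4-bis(benzyloxy)phenyl]allyl) | CC(C)(C)[Si](C)(C)O[C@@H]1[C@@H](c2c(OCc5ccccc5)c(Br)c3c(c2OCc5ccccc5)[C@H](c2c(O[Si](C(C)C)(C(C)C)C(C)C)cc(OCc5ccccc5)c(C/C=C/c6ccc(OCc5ccccc5)c(OCc5ccccc5)c6)c2O)[C@@H](O[Si](C)(C)C(C)(C)C)[C@@H](c2ccc(OCc5ccccc5)c(OCc5ccccc5)c2)O3)c2c(OCc5ccccc5)cc(OCc5ccccc5)cc2O[C@@H]1c1ccc(OCc5ccccc5)c(OCc5ccccc5)c1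
A2 | alternative 1 | siloxyalkyne: the same T–M dimer with a 2-(triisopropylsilyloxy)ethynyl group 4β on C4 of M | CC(C)(C)[Si](C)(C)O[C@@H]1[C@@H](c2c(OCc5ccccc5)c(Br)c3c(c2OCc5ccccc5)[C@H](C#CO[Si](C(C)C)(C(C)C)C(C)C)[C@@H](O[Si](C)(C)C(C)(C)C)[C@@H](c2ccc(OCc5ccccc5)c(OCc5ccccc5)c2)O3)c2c(OCc5ccccc5)cc(OCc5ccccc5)cc2O[C@@H]1c1ccc(OCc5ccccc5)c(OCc5ccccc5)c1
A3 | alternative 1 | 3-benzyloxy-4-[(E)-3-(3,4-bis(benzyloxy)phenyl)prop-2-enyl]cyclobut-2-en-1-one (racemic at C4) | O=C1C=C(OCc5ccccc5)C1C/C=C/c6ccc(OCc5ccccc5)c(OCc5ccccc5)c6
A4 | alternative 2 | perbenzylated trimer tri-gallate (henicosa-O-benzyl derivative of 17) | O=C(O[C@@H]1[C@@H](c2c(OCc5ccccc5)cc3c(c2OCc5ccccc5)[C@H](c2c(OCc5ccccc5)cc(OCc5ccccc5)c4c2O[C@H](c2ccc(OCc5ccccc5)c(OCc5ccccc5)c2)[C@H](OC(=O)c2cc(OCc5ccccc5)c(OCc5ccccc5)c(OCc5ccccc5)c2)C4)[C@@H](OC(=O)c2cc(OCc5ccccc5)c(OCc5ccccc5)c(OCc5ccccc5)c2)[C@@H](c2ccc(OCc5ccccc5)c(OCc5ccccc5)c2)O3)c2c(OCc5ccccc5)cc(OCc5ccccc5)cc2O[C@@H]1c1ccc(OCc5ccccc5)c(OCc5ccccc5)c1)c1cc(OCc5ccccc5)c(OCc5ccccc5)c(OCc5ccccc5)c1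
A5 | alternative 2 | o-hydroxybenzhydrol: 3,5-bis(benzyloxy)phenol linchpin bearing the perbenzylated T gallate (through its C4, 4β) para to the phenol and, ortho to the phenol, a CH(OH) group bonded to C8 of the perbenzylated L gallate (carbinol configuration undefined) | O=C(O[C@@H]1[C@@H](c2c(OCc5ccccc5)cc(O)c(c2OCc5ccccc5)C(O)c2c(OCc5ccccc5)cc(OCc5ccccc5)c4c2O[C@H](c2ccc(OCc5ccccc5)c(OCc5ccccc5)c2)[C@H](OC(=O)c2cc(OCc5ccccc5)c(OCc5ccccc5)c(OCc5ccccc5)c2)C4)c2c(OCc5ccccc5)cc(OCc5ccccc5)cc2O[C@@H]1c1ccc(OCc5ccccc5)c(OCc5ccccc5)c1)c1cc(OCc5ccccc5)c(OCc5ccccc5)c(OCc5ccccc5)c1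
A6 | alternative 2 | (Z)-2-[3,4-bis(benzyloxy)phenyl]ethenyl 3,4,5-tris(benzyloxy)benzoate | O=C(O/C=C\c1ccc(OCc5ccccc5)c(OCc5ccccc5)c1)c1cc(OCc5ccccc5)c(OCc5ccccc5)c(OCc5ccccc5)c1
A7 | alternative 3 | perbenzylated trimer with gallates on T and M, bromide on C8 of M, and unit L as 2-aryl-chroman-3-one | O=C(O[C@@H]1[C@@H](c2c(OCc5ccccc5)c(Br)c3c(c2OCc5ccccc5)[C@H](c2c(OCc5ccccc5)cc(OCc5ccccc5)c4c2O[C@H](c2ccc(OCc5ccccc5)c(OCc5ccccc5)c2)C(=O)C4)[C@@H](OC(=O)c2cc(OCc5ccccc5)c(OCc5ccccc5)c(OCc5ccccc5)c2)[C@@H](c2ccc(OCc5ccccc5)c(OCc5ccccc5)c2)O3)c2c(OCc5ccccc5)cc(OCc5ccccc5)cc2O[C@@H]1c1ccc(OCc5ccccc5)c(OCc5ccccc5)c1)c1cc(OCc5ccccc5)c(OCc5ccccc5)c(OCc5ccccc5)c1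
A8 | alternative 3 | α-diazo ketone: the T–M digallate of A7 carrying on C4 of M a ring A of L with free C8a–OH and, on C4a, a 3-diazo-3-[3,4-bis(benzyloxy)phenyl]-2-oxopropyl chain | O=C(O[C@@H]1[C@@H](c2c(OCc5ccccc5)c(Br)c3c(c2OCc5ccccc5)[C@H](c2c(OCc5ccccc5)cc(OCc5ccccc5)c(CC(=O)C(=[N+]=[N-])c4ccc(OCc5ccccc5)c(OCc5ccccc5)c4)c2O)[C@@H](OC(=O)c2cc(OCc5ccccc5)c(OCc5ccccc5)c(OCc5ccccc5)c2)[C@@H](c2ccc(OCc5ccccc5)c(OCc5ccccc5)c2)O3)c2c(OCc5ccccc5)cc(OCc5ccccc5)cc2O[C@@H]1c1ccc(OCc5ccccc5)c(OCc5ccccc5)c1)c1cc(OCc5ccccc5)c(OCc5ccccc5)c(OCc5ccccc5)c1
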